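**Retrosynthetic overview** (target numbering: C1 carries the exocyclic C7H2OBz, C2 is the alkene CH, C3 OMe, C4 OH, C5 OBz, C6 OH)
- The C1–C7 bond is made last: a Stille coupling joins an unprotected alkenyl bromide (the ring with O5 already benzoylated) to (tributylstannyl)methyl benzoate.
- The enabling feature is the vinylic C1–Br bond of the cyclohexene ring, on the sp2 carbon between C2 and the C6 carbinol. It is the bromine of bromobenzene, retained when the arene is dearomatised enzymatically to the cis-dihydrodiol starting material, so the flat benzene ring becomes the carbocycle with C5 and C6 already set.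
- Before it is exchanged for C7 the bromine does two further jobs. It deactivates its own alkene, so epoxidation goes to C3=C4 anti to the acetonide and methanol then opens the oxirane trans at allylic C3. Through allylic 1,2-strain it also holds O6–H pseudoaxial, so O5 can be benzoylated selectively.
- Forward order: diol, acetonide, anti-epoxide, trans-methoxy alcohol, triol, 5-O-benzoate, then coupling; the stannane is made in one step.
- The carbocycle is never formed or broken. The only rings made are a temporary dioxolane (step 1, removed in step 4) and an oxirane (step 2, opened in step 3).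

Key step: step 7

Remark on the chemistry: the (1S,2S)-cis-dihydrodiol of bromobenzene and (tributylstannyl)methanol are taken as purchasable, and the half-chair of the triol is assumed to place the hydroxyl next to C–Br pseudoaxial.

**Step 1**
Reactants: 1 (1S,2S)-3-bromocyclohexa-3,5-diene-1,2-diol
Product: 2 (3aS,7aS)-4-bromo-2,2-dimethyl-3a,7a-dihydro-1,3-benzodioxole
Conditions: 2,2-dimethoxypropane (5 equiv), p-TsOH·H2O (2 mol %), acetone, 0 °C → rt; product used without storage
Reagents that add atoms: 2,2-dimethoxypropane, COC(C)(C)OC
Why: Acid-catalysed transketalisation (acetonide formation) of the cis-1,2-diol should outpace acid-induced dehydration to bromophenol when the ketal reagent is in excess; no stereocentre is touched.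

**Step 2**
Reactants: 2 (3aS,7aS)-4-bromo-2,2-dimethyl-3a,7a-dihydro-1,3-benzodioxole
Product: 3 (3aS,5aR,6aR,6bS)-4-bromo-2,2-dimethyl-3a,5a,6a,6b-tetrahydrooxireno[2,3-e][1,3]benzodioxole (oxirane on the face opposite the dioxolane)
Conditions: mCPBA (1.2 equiv), CH2Cl2, 0 °C → rt
Reagents that add atoms: mCPBA (3-chloroperoxybenzoic acid), OOC(=O)c1cccc(Cl)c1
Why: In this Prilezhaev epoxidation the peracid should attack the more electron-rich, bromine-free C3=C4 alkene from the face opposite the dioxolane ring, which sets both oxirane carbons anti to the diol oxygens by substrate control.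

**Step 3**
Reactants: 3 (3aS,5aR,6aR,6bS)-4-bromo-2,2-dimethyl-3a,5a,6a,6b-tetrahydrooxireno[2,3-e][1,3]benzodioxole
Product: 4 (3aS,4R,5S,7aS)-7-bromo-5-methoxy-2,2-dimethyl-3a,4,5,7a-tetrahydro-1,3-benzodioxol-4-ol
Conditions: MeOH (solvent), (+)-10-camphorsulfonic acid (5 mol %), 0 °C → rt
Reagents that add atoms: methanol, CO
Why: In this acid-catalysed epoxide ring opening, methanol should attack the allylically activated oxirane carbon with inversion (SN2-type), giving the trans-methoxy alcohol and so setting the future C3 (OMe) and C4 (OH) centres.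

**Step 4**
Reactants: 4 (3aS,4R,5S,7aS)-7-bromo-5-methoxy-2,2-dimethyl-3a,4,5,7a-tetrahydro-1,3-benzodioxol-4-ol
Product: 5 (1S,2S,3S,6S)-4-bromo-6-methoxycyclohex-4-ene-1,2,3-triol
Conditions: 80% aq. AcOH, 50 °C
Reagents that add atoms: none
Why: Acid hydrolysis of the isopropylidene acetal should free the cis-diol, while the allylic methyl ether, the alkenyl bromide and all stereocentres are expected to survive these mild conditions.

**Step 5**
Reactants: 5 (1S,2S,3S,6S)-4-bromo-6-methoxycyclohex-4-ene-1,2,3-triol
Product: 6 (1S,2S,5S,6R)-3-bromo-2,6-dihydroxy-5-methoxycyclohex-3-en-1-yl benzoate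
Conditions: BzCl (1.1 equiv), Ph2BOCH2CH2NH2 (2-aminoethyl diphenylborinate, 10 mol %), i-Pr2NEt (1.5 equiv), MeCN, rt
Reagents that add atoms: benzoyl chloride, O=C(Cl)c1ccccc1
Why: In this borinic-acid-catalysed site-selective acylation of a cis-1,2-diol, the catalyst should bind the cis pair O5/O6 (target numbering) as a tetracoordinate borinate and pass the benzoyl group to the equatorial oxygen O5, while the pseudoaxial O6–H next to C–Br and the trans-disposed O4–H stay free; no stereocentre is formed or touched.

**Step 6**
Reactants: 7 (tributylstannyl)methanol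
Product: 8 (tributylstannyl)methyl benzoate
Conditions: BzCl (1.1 equiv), Et3N (1.5 equiv), 4-(dimethylamino)pyridine (5 mol %), CH2Cl2, 0 °C → rt
Reagents that add atoms: benzoyl chloride, O=C(Cl)c1ccccc1
Why: This is a nucleophilic acyl substitution (amine-catalysed O-benzoylation) of a primary alcohol, to which the C–Sn bonds are inert.

**Step 7**
Reactants: 6 (1S,2S,5S,6R)-3-bromo-2,6-dihydroxy-5-methoxycyclohex-3-en-1-yl benzoate; 8 (tributylstannyl)methyl benzoate
Product: 9 [(3S,4R,5R,6R)-5-(benzoyloxy)-4,6-dihydroxy-3-methoxycyclohex-1-en-1-yl]methyl benzoate (CNP0349013.6)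
Conditions: 8 (1.5 equiv), Pd2(dba)3 (2.5 mol %), AsPh3 (20 mol %), CuI (10 mol %), degassed DMF, 50 °C
Reagents that add atoms: none
Why: This is a Migita–Kosugi–Stille coupling: zerovalent palladium inserts into the vinylic C1–Br bond of 6, the benzoyloxymethyl group passes from tin through a monovalent copper intermediate to palladium (the ester carbonyl chelates the metal, so this α-oxygenated sp3 group should transfer in preference to butyl), and reductive elimination forges C1–C7. The closest known reaction types are the Stille hydroxymethylation of alkenyl and aryl halides with (tributylstannyl)methanol and the palladium/copper couplings of α-acyloxyalkyl stannanes; alkenyl bromides derived from arene cis-dihydrodiols are established Stille partners. No ring is closed and no stereocentre is created; the four existing centres are spectators because no C–O bond at sp3 carbon is touched, and the alkene position is fixed by where the bromine sat. The selectivity needed is chemoselectivity: reaction at C–Br only, with the benzoate staying on O5 and the C4 and C6 hydroxyls left free, which the neutral, base-free and fluoride-free medium at moderate temperature is expected to secure. In this one operation C7 and the second benzoate (8 of the 22 carbon atoms) are delivered to an unprotected partner, so no deprotection follows.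

**Compound list**
1 | (1S,2S)-3-bromocyclohexa-3,5-diene-1,2-diol | O[C@H]1C=CC=C(Br)[C@H]1O | starting material
2 | (3aS,7aS)-4-bromo-2,2-dimethyl-3a,7a-dihydro-1,3-benzodioxole | CC1(C)O[C@H]2C=CC=C(Br)[C@H]2O1 | intermediate
3 | (3aS,5aR,6aR,6bS)-4-bromo-2,2-dimethyl-3a,5a,6a,6b-tetrahydrooxireno[2,3-e][1,3]benzodioxole (anti-epoxide) | O1[C@@H]2C=C(Br)[C@H]3OC(C)(C)O[C@H]3[C@H]12 | intermediate
4 | (3aS,4R,5S,7aS)-7-bromo-5-methoxy-2,2-dimethyl-3a,4,5,7a-tetrahydro-1,3-benzodioxol-4-ol | CO[C@H]1C=C(Br)[C@H]2OC(C)(C)O[C@H]2[C@@H]1O | intermediate
5 | (1S,2S,3S,6S)-4-bromo-6-methoxycyclohex-4-ene-1,2,3-triol | CO[C@H]1C=C(Br)[C@@H](O)[C@@H](O)[C@@H]1O | intermediate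
6 | (1S,2S,5S,6R)-3-bromo-2,6-dihydroxy-5-methoxycyclohex-3-en-1-yl benzoate | CO[C@H]1C=C(Br)[C@@H](O)[C@@H](OC(=O)c2ccccc2)[C@@H]1O | intermediate
7 | (tributylstannyl)methanol | CCCC[Sn](CCCC)(CCCC)CO | starting material
8 | (tributylstannyl)methyl benzoate | CCCC[Sn](CCCC)(CCCC)COC(=O)c1ccccc1 | intermediate
9 | [(3S,4R,5R,6R)-5-(benzoyloxy)-4,6-dihydroxy-3-methoxycyclohex-1-en-1-yl]methyl benzoate | CO[C@H]1C=C(COC(=O)c2ccccc2)[C@@H](O)[C@@H](OC(=O)c2ccccc2)[C@@H]1O | target

Total step count: 7
Longest linear sequence: 6 steps (steps 1–5 and 7)

**Steps most likely to fail**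

Step 7. The transfer of the sp3 benzoyloxymethyl group from tin may be slow, so that butyl transfer and protodebromination compete, and zerovalent palladium may ionise the allylic benzoate of the product. The fallback brings C7 in one oxidation level higher, as carbon monoxide. It sets out from 4: methoxycarbonylation (Pd(OAc)2, Xantphos, CO 1 atm, MeOH, Et3N, DMF, 70 °C) should give the methyl ester F1. DIBAL-H (CH2Cl2, −78 °C) should reduce it to the allylic alcohol F2. BzCl (1.05 equiv), pyridine, CH2Cl2, −40 °C should acylate only the primary hydroxyl and give the primary benzoate F3. 80% aq. AcOH at 50 °C should release the triol F4, and benzoylation of O5 under the conditions of step 5 should bring the route back at 9.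

Step 5. Discrimination between the three secondary hydroxyls may be incomplete, with over-benzoylation, acylation at O4, or base-induced benzoyl migration between neighbouring oxygens. The fallback uses temporary protection so that only the cis pair is free when the benzoate is introduced. It sets out from 4: NaH, 4-methoxybenzyl chloride, Bu4NI (cat.), DMF, 0 °C should give the 4-methoxybenzyl ether F5. 80% aq. AcOH at 50 °C should give the diol F6. BzCl with the borinate catalyst of step 5 should then give the benzoate F7, the choice being only between the equatorial and the pseudoaxial oxygen. DDQ in CH2Cl2–pH 7 buffer at 0 °C should remove the ether and bring the route back at 6.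

Step 3. The opening may drift toward an allyl-cation pathway with loss of stereochemical fidelity at the allylic carbon, and the dioxolane may be methanolysed prematurely. The fallback replaces the oxirane by a cyclic sulfate that is opened under basic SN2 conditions. It sets out from 2: OsO4 (cat.), N-methylmorpholine N-oxide, acetone–H2O should dihydroxylate the bromine-free alkene anti to the dioxolane and give the cis-diol F8. SO2Cl2, Et3N, CH2Cl2, −78 °C should give the cyclic sulfate F9. NaOMe in MeOH (0 °C → rt) should attack the allylic carbon with inversion and give the sulfate monoester sodium salt F10. H2SO4 (cat.) in THF with H2O (2 equiv) at rt should hydrolyse the monoester and bring the route back at 4.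

**Further compounds**
F1 | step 7 | methyl ester (CO2Me in place of Br of 4) | CO[C@H]1C=C(C(=O)OC)[C@H]2OC(C)(C)O[C@H]2[C@@H]1O
F2 | step 7 | allylic alcohol (CH2OH in place of Br of 4) | CO[C@H]1C=C(CO)[C@H]2OC(C)(C)O[C@H]2[C@@H]1O
F3 | step 7 | primary benzoate (CH2OBz in place of Br of 4) | CO[C@H]1C=C(COC(=O)c3ccccc3)[C@H]2OC(C)(C)O[C@H]2[C@@H]1O
F4 | step 7 | triol (9 without the benzoyl group on O5) | CO[C@H]1C=C(COC(=O)c2ccccc2)[C@@H](O)[C@@H](O)[C@@H]1O
F5 | step 5 | 4-methoxybenzyl ether of 4 | CO[C@H]1C=C(Br)[C@H]2OC(C)(C)O[C@H]2[C@@H]1OCc3ccc(OC)cc3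
F6 | step 5 | diol (4-methoxybenzyl ether of 5 at the hydroxyl trans to both neighbours) | CO[C@H]1C=C(Br)[C@@H](O)[C@@H](O)[C@@H]1OCc2ccc(OC)cc2
F7 | step 5 | benzoate (4-methoxybenzyl ether of 6) | CO[C@H]1C=C(Br)[C@@H](O)[C@@H](OC(=O)c2ccccc2)[C@@H]1OCc2ccc(OC)cc2
F8 | step 3 | cis-diol (both hydroxyls anti to the dioxolane) | O[C@@H]1C=C(Br)[C@H]2OC(C)(C)O[C@H]2[C@@H]1O
F9 | step 3 | cyclic sulfate of F8 | O=S1(=O)O[C@@H]2C=C(Br)[C@H]3OC(C)(C)O[C@H]3[C@@H]2O1
F10 | step 3 | sulfate monoester sodium salt (O-sulfate of 4) | CO[C@H]1C=C(Br)[C@H]2OC(C)(C)O[C@H]2[C@@H]1OS(=O)(=O)[O-].[Na+]
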